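**Easy step.** J loses half of itself in 0.138 d, far shorter than the 6.0 d of alder and the 6.0 d that oak holds it on average. The amount of Q therefore turns on its own loss to Z, the rate-limiting step of the passage from J to Z, with a constant below that of J. Nothing past Z returns to Q.

- oak: J 0.27 M; a single well-mixed tank run continuously and read at steady state, 6.0 d in it on average
- alder: J 0.27 M; time 6.0 d; a closed flask charged with all of it at once and left for 6.0 d

    Z → X (k1 = 0.00102 /min)
    J → Q (k2 = 0.00350 /min)
    L → G (k3 = 0.00248 /min)
    Q → Z (k4 = 3.33 × 10⁻⁴ /min)
    Z → L (k5 = 3.89 × 10⁻⁴ /min)

* the set-up with the highest amount of Q at the outlet or at the end, in percent of the J put in ("none" if the first two lie within 2 percentage points) (oak / alder / none)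
* amount of Q at the outlet or at the end, in percent of the J put in, oak
* amount of Q at the outlet or at the end, in percent of the J put in, alder

- the stated concentrations are those of everything mixed, before any reaction; amounts are the same in each set-up
- run time (alder): 6.0 d

**Age count.** The number 2.88 is the age count of Q: the constant of its loss times the time held, on average in oak. In powers of ten, that is 1.25 decades.

**Alder bracket.** Q born at the first instant in alder carries the whole count, and those decades give a floor of 5.63%. Q born later is younger. Taking J's mean delay of 0.198 d off the age lifts the floor to 6.19%. The ceiling is the first floor times 1.11, the constant of J over the gap between the two constants, and my figure for alder is that 6.22%.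

**Oak bracket.** The steady tank oak divides the converted share of J by one plus the count, and a full conversion gives a ceiling of 25.8%. At most 3.31% of J stays unconverted in oak, so the floor is 24.9%. My choice is oak, whose floor stands 19 percentage points above the ceiling of alder, against the margin of 2 points.

**The forecast.** It names oak, with 24.97% for oak and 6.22% for alder, both inside these brackets. Its grounds: “The tank wins because its residence-time spread leaves Q unconsumed”.

**The run.** The simulation puts oak first, with Q at 25.0% of the J put in for oak and 6.22% for alder. The outlet of oak holds 3.20% of the charged J, and the remainder divided by one plus the age count gives 25.0%. Alder left for 60.0 d has an age count of 28.8, or 12.5 decades, and its Q reads 0%.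

The numbers of this flask are made up.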